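**Retrosynthetic overview**
1. Rings A and B are bought as arenes. Ring C is formed last, by acid-triggered MOM loss and 6-endo ring closure of the (αR,βS)-chalcone epoxide 32 to give target 35.
2. Epoxide 32 comes from chalcone 31 by Juliá–Colonna epoxidation. Chalcone 31 comes from acetophenone 27 and aldehyde 29 by Claisen–Schmidt aldol condensation, the key C–C bond (C2–C3 of ring C).
3. Acetophenone 27 comes from arene 23 by ortho-lithiation and acetylation. The isopropenyl group comes from a methyl ketone (Wittig) and the tertiary alcohol from a prenyl group (Mukaiyama hydration).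
4. The side-chain stereocentre is set by Evans alkylation of arylpropanoyl oxazolidinone 12 with prenyl bromide.
5. Imide 12 comes from 5-methoxyresorcinol via the bis-MOM ether, ortho-lithiation/formylation, Wittig, hydrogenation and saponification.

Assumption: carbon building blocks and the chiral auxiliary are numbered as compounds; protecting-group reagents, one-carbon donors and heteroatom donors are listed only as reagents.

**Route**

Step 1
Reactants: 1 5-methoxybenzene-1,3-diol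
Product: 2 1-methoxy-3,5-bis(methoxymethoxy)benzene
Conditions: MOMCl, iPr2NEt, CH2Cl2, 0 °C → rt
Reagents that add atoms: chloromethyl methyl ether (COCCl)
Why: Twofold O-alkylation (MOM ether formation) masks both phenols and installs the directing groups for the two later ortho-lithiations.

Step 2
Reactants: 2 1-methoxy-3,5-bis(methoxymethoxy)benzene
Product: 5 4-methoxy-2,6-bis(methoxymethoxy)benzaldehyde, via aryllithium 3 (not isolated), via lithium aminoalkoxide 4 (not isolated)
Conditions: n-BuLi, TMEDA, THF, 0 °C; DMF, 0 °C → rt; H2O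
Reagents that add atoms: N,N-dimethylformamide (CN(C)C=O)
Why: Directed ortho-metalation removes the C–H flanked by the two chelating OMOM groups (stronger directors than OMe), and the aryllithium is formylated by DMF.

Step 3
Reactants: 5 4-methoxy-2,6-bis(methoxymethoxy)benzaldehyde; 6 ethyl (triphenylphosphoranylidene)acetate
Product: 7 ethyl (2E)-3-[4-methoxy-2,6-bis(methoxymethoxy)phenyl]prop-2-enoate
Conditions: toluene, 100 °C
Reagents that add atoms: none
Why: Wittig olefination with the stabilised ylide gives the E-cinnamate under neutral conditions (the geometry is erased in step 4).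

Step 4
Reactants: 7 ethyl (2E)-3-[4-methoxy-2,6-bis(methoxymethoxy)phenyl]prop-2-enoate
Product: 8 ethyl 3-[4-methoxy-2,6-bis(methoxymethoxy)phenyl]propanoate
Conditions: H2 (1 atm), 10% Pd/C, EtOAc, rt
Reagents that add atoms: none
Why: Catalytic hydrogenation saturates the conjugated C=C while the aryl MOM ethers and the ester are inert.

Step 5
Reactants: 8 ethyl 3-[4-methoxy-2,6-bis(methoxymethoxy)phenyl]propanoate
Product: 9 3-[4-methoxy-2,6-bis(methoxymethoxy)phenyl]propanoic acid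
Conditions: LiOH·H2O, THF/MeOH/H2O, rt; then 1 M HCl to pH 3–4, 0 °C
Reagents that add atoms: lithium hydroxide ([Li+].[OH-])
Why: Ester saponification, with a brief cold acidification that aryl MOM ethers tolerate.

Step 6
Reactants: 9 3-[4-methoxy-2,6-bis(methoxymethoxy)phenyl]propanoic acid; 10 (4R)-4-benzyl-1,3-oxazolidin-2-one
Product: 12 (4R)-4-benzyl-3-{3-[4-methoxy-2,6-bis(methoxymethoxy)phenyl]propanoyl}-1,3-oxazolidin-2-one, via mixed pivalic anhydride 11 (not isolated)
Conditions: PivCl, Et3N, THF, −20 °C; then LiCl, 10, −20 °C → rt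
Reagents that add atoms: none
Why: N-acylation of the Evans auxiliary through the mixed pivalic anhydride, with LiCl making the oxazolidinone nucleophilic enough under mild amine base.

Step 7
Reactants: 12 (4R)-4-benzyl-3-{3-[4-methoxy-2,6-bis(methoxymethoxy)phenyl]propanoyl}-1,3-oxazolidin-2-one; 13 1-bromo-3-methylbut-2-ene
Product: 15 (4R)-4-benzyl-3-[(2R)-2-{[4-methoxy-2,6-bis(methoxymethoxy)phenyl]methyl}-5-methylhex-4-enoyl]-1,3-oxazolidin-2-one, via sodium Z-enolate 14 (not isolated)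
Conditions: NaN(SiMe3)2, THF, −78 °C; then 13, −78 → −40 °C
Reagents that add atoms: none
Why: Evans asymmetric alkylation, in which the chelated Z-enolate is attacked by the allylic bromide on the face away from the benzyl group of the (R)-auxiliary, sets the (R) side-chain centre (dr ≥ 95:5, minor isomer removed by chromatography).

Step 8
Reactants: 15 (4R)-4-benzyl-3-[(2R)-2-{[4-methoxy-2,6-bis(methoxymethoxy)phenyl]methyl}-5-methylhex-4-enoyl]-1,3-oxazolidin-2-one
Product: 17 (2R)-2-{[4-methoxy-2,6-bis(methoxymethoxy)phenyl]methyl}-5-methylhex-4-enoic acid, via peroxy acid 16 (not isolated)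
Conditions: LiOH, 30% H2O2, THF/H2O, 0 °C; aq. Na2SO3; 1 M HCl to pH 3
Reagents that add atoms: hydrogen peroxide (OO)
Why: Hydroperoxide-mediated exocyclic imide cleavage frees the acid without epimerisation and returns the auxiliary, and sulfite reduces the peracid.

Step 9
Reactants: 17 (2R)-2-{[4-methoxy-2,6-bis(methoxymethoxy)phenyl]methyl}-5-methylhex-4-enoic acid
Product: 19 (2R)-N-methoxy-2-{[4-methoxy-2,6-bis(methoxymethoxy)phenyl]methyl}-N,5-dimethylhex-4-enamide, via acyl imidazole 18 (not isolated)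
Conditions: CDI, THF, rt; then MeNHOMe·HCl, rt
Reagents that add atoms: N,O-dimethylhydroxylamine hydrochloride (CNOC.Cl)
Why: Amide coupling through the acyl imidazole gives the Weinreb amide under near-neutral conditions that leave the α-centre intact.

Step 10
Reactants: 19 (2R)-N-methoxy-2-{[4-methoxy-2,6-bis(methoxymethoxy)phenyl]methyl}-N,5-dimethylhex-4-enamide
Product: 21 (3R)-3-{[4-methoxy-2,6-bis(methoxymethoxy)phenyl]methyl}-6-methylhept-5-en-2-one, via magnesium hemiaminal chelate 20 (not isolated)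
Conditions: MeMgBr, THF, 0 °C; H2O
Reagents that add atoms: methylmagnesium bromide (C[Mg]Br)
Why: Weinreb ketone synthesis, in which the chelated tetrahedral adduct stops at mono-addition and releases the methyl ketone only on work-up.

Step 11
Reactants: 21 (3R)-3-{[4-methoxy-2,6-bis(methoxymethoxy)phenyl]methyl}-6-methylhept-5-en-2-one
Product: 22 (3R)-6-hydroxy-3-{[4-methoxy-2,6-bis(methoxymethoxy)phenyl]methyl}-6-methylheptan-2-one
Conditions: Co(acac)2 (20 mol %), PhSiH3, O2 (1 atm), THF, rt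
Reagents that add atoms: dioxygen (O=O)
Why: Mukaiyama hydration (cobalt-mediated hydrogen-atom transfer, then O2 trapping) gives the Markovnikov tertiary alcohol at the only alkene present, under neutral conditions that do not touch the α-stereocentre.

Step 12
Reactants: 22 (3R)-6-hydroxy-3-{[4-methoxy-2,6-bis(methoxymethoxy)phenyl]methyl}-6-methylheptan-2-one
Product: 23 (5R)-5-{[4-methoxy-2,6-bis(methoxymethoxy)phenyl]methyl}-2,6-dimethylhept-6-en-2-ol
Conditions: Ph3PCH3Br, KN(SiMe3)2 (3 equiv of ylide), THF, 0 °C; then 22, 0 °C → rt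
Reagents that add atoms: methyltriphenylphosphonium bromide (C[P+](c1ccccc1)(c1ccccc1)c1ccccc1.[Br-])
Why: Wittig methylenation with excess preformed ylide (one equivalent is held by the OH) turns the methyl ketone into the isopropenyl group, since addition to the unhindered C=O outruns enolisation at the tertiary α-carbon.

Step 13
Reactants: 23 (5R)-5-{[4-methoxy-2,6-bis(methoxymethoxy)phenyl]methyl}-2,6-dimethylhept-6-en-2-ol; 24 N-methoxy-N-methylacetamide
Product: 27 1-{3-[(2R)-5-hydroxy-5-methyl-2-(prop-1-en-2-yl)hexyl]-6-methoxy-2,4-bis(methoxymethoxy)phenyl}ethan-1-one, via dilithiated arene 25 (not isolated), via lithium hemiaminal adduct 26 (not isolated)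
Conditions: n-BuLi (2.3 equiv), TMEDA, THF, −20 → 0 °C; then 24, −78 → 0 °C; H2O
Reagents that add atoms: none
Why: After the alkoxide forms, directed ortho-metalation takes one of the two equivalent aryl C–H (each between OMOM and OMe), and acylation by the Weinreb amide gives the acetophenone without over-addition.

Step 14
Reactants: 28 2,4-dihydroxybenzaldehyde
Product: 29 2,4-bis(methoxymethoxy)benzaldehyde
Conditions: MOMCl, K2CO3, acetone, reflux
Reagents that add atoms: chloromethyl methyl ether (COCCl)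
Why: Base-mediated MOM ether formation protects both phenols of the ring B aldehyde against the basic and oxidative steps that follow.

Step 15
Reactants: 27 1-{3-[(2R)-5-hydroxy-5-methyl-2-(prop-1-en-2-yl)hexyl]-6-methoxy-2,4-bis(methoxymethoxy)phenyl}ethan-1-one; 29 2,4-bis(methoxymethoxy)benzaldehyde
Product: 31 (2E)-3-[2,4-bis(methoxymethoxy)phenyl]-1-{3-[(2R)-5-hydroxy-5-methyl-2-(prop-1-en-2-yl)hexyl]-6-methoxy-2,4-bis(methoxymethoxy)phenyl}prop-2-en-1-one, via aldol adduct 30 (not isolated)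
Conditions: KOH, EtOH/H2O, rt
Reagents that add atoms: none
Why: Claisen–Schmidt crossed aldol condensation, in which the ketone enolate adds to the non-enolisable aldehyde and E1cB dehydration gives the E-chalcone, forms the future C2–C3 bond of ring C.

Step 16
Reactants: 31 (2E)-3-[2,4-bis(methoxymethoxy)phenyl]-1-{3-[(2R)-5-hydroxy-5-methyl-2-(prop-1-en-2-yl)hexyl]-6-methoxy-2,4-bis(methoxymethoxy)phenyl}prop-2-en-1-one
Product: 32 {(2R,3S)-3-[2,4-bis(methoxymethoxy)phenyl]oxiran-2-yl}{3-[(2R)-5-hydroxy-5-methyl-2-(prop-1-en-2-yl)hexyl]-6-methoxy-2,4-bis(methoxymethoxy)phenyl}methanone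
Conditions: poly-L-leucine, urea–H2O2, DBU, THF, rt
Reagents that add atoms: urea–hydrogen peroxide (NC(N)=O.OO)
Why: Juliá–Colonna asymmetric nucleophilic (Weitz–Scheffer) epoxidation attacks only the electron-poor enone, leaves the isolated isopropenyl alkene alone, and the helical poly-L-leucine delivers the (αR,βS)-trans-epoxide.

Step 17
Reactants: 32 {(2R,3S)-3-[2,4-bis(methoxymethoxy)phenyl]oxiran-2-yl}{3-[(2R)-5-hydroxy-5-methyl-2-(prop-1-en-2-yl)hexyl]-6-methoxy-2,4-bis(methoxymethoxy)phenyl}methanone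
Product: 35 (2R,3R)-2-(2,4-dihydroxyphenyl)-3,7-dihydroxy-8-[(2R)-5-hydroxy-5-methyl-2-(prop-1-en-2-yl)hexyl]-5-methoxy-2,3-dihydro-4H-chromen-4-one, via free 2′-phenol epoxide 33 (not isolated), via tris-MOM flavanonol 34 (not isolated)
Conditions: HCl (ca. 1 M) in MeOH, 0 °C → rt
Reagents that add atoms: none
Why: Acidic acetal cleavage frees the 2′-phenol (the MOM next to the C=O goes first), which opens the protonated epoxide 6-endo at the benzylic carbon with inversion to the 2,3-trans (2R,3R) ring while C3 keeps its configuration, and the remaining MOM groups are then lost.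

**Compound list**
1 | 5-methoxybenzene-1,3-diol (5-methoxyresorcinol) | COc1cc(O)cc(O)c1 | starting material
2 | 1-methoxy-3,5-bis(methoxymethoxy)benzene | COCOc1cc(OC)cc(OCOC)c1 | intermediate
3 | [4-methoxy-2,6-bis(methoxymethoxy)phenyl]lithium | COCOc1cc(OC)cc(OCOC)c1[Li] | intermediate
4 | lithium (dimethylamino)[4-methoxy-2,6-bis(methoxymethoxy)phenyl]methanolate | COCOc1cc(OC)cc(OCOC)c1C(O[Li])N(C)C | intermediate
5 | 4-methoxy-2,6-bis(methoxymethoxy)benzaldehyde | COCOc1cc(OC)cc(OCOC)c1C=O | intermediate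
6 | ethyl (triphenylphosphoranylidene)acetate | CCOC(=O)C=P(c1ccccc1)(c1ccccc1)c1ccccc1 | starting material
7 | ethyl (2E)-3-[4-methoxy-2,6-bis(methoxymethoxy)phenyl]prop-2-enoate | CCOC(=O)/C=C/c1c(OCOC)cc(OC)cc1OCOC | intermediate
8 | ethyl 3-[4-methoxy-2,6-bis(methoxymethoxy)phenyl]propanoate | CCOC(=O)CCc1c(OCOC)cc(OC)cc1OCOC | intermediate
9 | 3-[4-methoxy-2,6-bis(methoxymethoxy)phenyl]propanoic acid | OC(=O)CCc1c(OCOC)cc(OC)cc1OCOC | intermediate
10 | (4R)-4-benzyl-1,3-oxazolidin-2-one | O=C1N[C@H](Cc2ccccc2)CO1 | starting material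
11 | 3-[4-methoxy-2,6-bis(methoxymethoxy)phenyl]propanoic pivalic anhydride | CC(C)(C)C(=O)OC(=O)CCc1c(OCOC)cc(OC)cc1OCOC | intermediate
12 | (4R)-4-benzyl-3-{3-[4-methoxy-2,6-bis(methoxymethoxy)phenyl]propanoyl}-1,3-oxazolidin-2-one | O=C(CCc1c(OCOC)cc(OC)cc1OCOC)N1[C@H](Cc2ccccc2)COC1=O | intermediate
13 | 1-bromo-3-methylbut-2-ene (prenyl bromide) | CC(C)=CCBr | starting material
14 | sodium (Z)-enolate of 12 | [Na+].[O-]/C(=C\Cc1c(OCOC)cc(OC)cc1OCOC)N1[C@H](Cc2ccccc2)COC1=O | intermediate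
15 | (4R)-4-benzyl-3-[(2R)-2-{[4-methoxy-2,6-bis(methoxymethoxy)phenyl]methyl}-5-methylhex-4-enoyl]-1,3-oxazolidin-2-one | CC(C)=CC[C@H](Cc1c(OCOC)cc(OC)cc1OCOC)C(=O)N1[C@H](Cc2ccccc2)COC1=O | intermediate
16 | (2R)-2-{[4-methoxy-2,6-bis(methoxymethoxy)phenyl]methyl}-5-methylhex-4-eneperoxoic acid | CC(C)=CC[C@H](Cc1c(OCOC)cc(OC)cc1OCOC)C(=O)OO | intermediate
17 | (2R)-2-{[4-methoxy-2,6-bis(methoxymethoxy)phenyl]methyl}-5-methylhex-4-enoic acid | CC(C)=CC[C@H](Cc1c(OCOC)cc(OC)cc1OCOC)C(=O)O | intermediate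
18 | (2R)-1-(1H-imidazol-1-yl)-2-{[4-methoxy-2,6-bis(methoxymethoxy)phenyl]methyl}-5-methylhex-4-en-1-one | CC(C)=CC[C@H](Cc1c(OCOC)cc(OC)cc1OCOC)C(=O)n1ccnc1 | intermediate
19 | (2R)-N-methoxy-2-{[4-methoxy-2,6-bis(methoxymethoxy)phenyl]methyl}-N,5-dimethylhex-4-enamide | CC(C)=CC[C@H](Cc1c(OCOC)cc(OC)cc1OCOC)C(=O)N(C)OC | intermediate
20 | bromomagnesium hemiaminal alkoxide from 19 (tetrahedral Weinreb adduct) | CC(C)=CC[C@H](Cc1c(OCOC)cc(OC)cc1OCOC)C(C)(O[Mg]Br)N(C)OC | intermediate
21 | (3R)-3-{[4-methoxy-2,6-bis(methoxymethoxy)phenyl]methyl}-6-methylhept-5-en-2-one | CC(C)=CC[C@H](Cc1c(OCOC)cc(OC)cc1OCOC)C(C)=O | intermediate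
22 | (3R)-6-hydroxy-3-{[4-methoxy-2,6-bis(methoxymethoxy)phenyl]methyl}-6-methylheptan-2-one (may equilibrate with its cyclic hemiketal) | CC(C)(O)CC[C@H](Cc1c(OCOC)cc(OC)cc1OCOC)C(C)=O | intermediate
23 | (5R)-5-{[4-methoxy-2,6-bis(methoxymethoxy)phenyl]methyl}-2,6-dimethylhept-6-en-2-ol | CC(C)(O)CC[C@H](Cc1c(OCOC)cc(OC)cc1OCOC)C(C)=C | intermediate
24 | N-methoxy-N-methylacetamide | CC(=O)N(C)OC | starting material
25 | dilithiated 23 (lithium alkoxide, aryllithium between OMOM and OMe) | [Li]OC(C)(C)CC[C@H](Cc1c(OCOC)cc(OC)c([Li])c1OCOC)C(C)=C | intermediate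
26 | dilithium tetrahedral adduct of 25 and 24 | [Li]OC(C)(C)CC[C@H](Cc1c(OCOC)cc(OC)c(C(C)(O[Li])N(C)OC)c1OCOC)C(C)=C | intermediate
27 | 1-{3-[(2R)-5-hydroxy-5-methyl-2-(prop-1-en-2-yl)hexyl]-6-methoxy-2,4-bis(methoxymethoxy)phenyl}ethan-1-one | CC(C)(O)CC[C@H](Cc1c(OCOC)cc(OC)c(C(C)=O)c1OCOC)C(C)=C | intermediate
28 | 2,4-dihydroxybenzaldehyde | O=Cc1ccc(O)cc1O | starting material
29 | 2,4-bis(methoxymethoxy)benzaldehyde | O=Cc1ccc(OCOC)cc1OCOC | intermediate
30 | 3-[2,4-bis(methoxymethoxy)phenyl]-3-hydroxy-1-{3-[(2R)-5-hydroxy-5-methyl-2-(prop-1-en-2-yl)hexyl]-6-methoxy-2,4-bis(methoxymethoxy)phenyl}propan-1-one (C3 epimers) | CC(C)(O)CC[C@H](Cc1c(OCOC)cc(OC)c(C(=O)CC(O)c2ccc(OCOC)cc2OCOC)c1OCOC)C(C)=C | intermediate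
31 | (2E)-3-[2,4-bis(methoxymethoxy)phenyl]-1-{3-[(2R)-5-hydroxy-5-methyl-2-(prop-1-en-2-yl)hexyl]-6-methoxy-2,4-bis(methoxymethoxy)phenyl}prop-2-en-1-one | CC(C)(O)CC[C@H](Cc1c(OCOC)cc(OC)c(C(=O)/C=C/c2ccc(OCOC)cc2OCOC)c1OCOC)C(C)=C | intermediate
32 | {(2R,3S)-3-[2,4-bis(methoxymethoxy)phenyl]oxiran-2-yl}{3-[(2R)-5-hydroxy-5-methyl-2-(prop-1-en-2-yl)hexyl]-6-methoxy-2,4-bis(methoxymethoxy)phenyl}methanone | CC(C)(O)CC[C@H](Cc1c(OCOC)cc(OC)c(C(=O)[C@@H]2O[C@H]2c3ccc(OCOC)cc3OCOC)c1OCOC)C(C)=C | intermediate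
33 | {(2R,3S)-3-[2,4-bis(methoxymethoxy)phenyl]oxiran-2-yl}{2-hydroxy-3-[(2R)-5-hydroxy-5-methyl-2-(prop-1-en-2-yl)hexyl]-6-methoxy-4-(methoxymethoxy)phenyl}methanone | CC(C)(O)CC[C@H](Cc1c(OCOC)cc(OC)c(C(=O)[C@@H]2O[C@H]2c3ccc(OCOC)cc3OCOC)c1O)C(C)=C | intermediate
34 | (2R,3R)-2-[2,4-bis(methoxymethoxy)phenyl]-3-hydroxy-8-[(2R)-5-hydroxy-5-methyl-2-(prop-1-en-2-yl)hexyl]-5-methoxy-7-(methoxymethoxy)-2,3-dihydro-4H-chromen-4-one | CC(C)(O)CC[C@H](Cc1c(OCOC)cc(OC)c2c1O[C@H](c1ccc(OCOC)cc1OCOC)[C@@H](O)C2=O)C(C)=C | intermediate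
35 | (2R,3R)-2-(2,4-dihydroxyphenyl)-3,7-dihydroxy-8-[(2R)-5-hydroxy-5-methyl-2-(prop-1-en-2-yl)hexyl]-5-methoxy-2,3-dihydro-4H-chromen-4-one | C=C(C)[C@H](CCC(C)(C)O)Cc1c(O)cc(OC)c2c1O[C@H](c1ccc(O)cc1O)[C@@H](O)C2=O | target

**Step count**
Total: 17 steps. Longest linear sequence: 16 steps (steps 1–13 and 15–17, from 1 to 35); step 14 is a one-step branch.

**Steps most likely to fail, with fallbacks**

Step 16 is the weakest point. The enone carries a doubly ortho-substituted, electron-rich aryl ketone and an electron-rich β-aryl group, so the poly-L-leucine epoxidation may be slow or poorly selective. The fallback sets out from chalcone 31 and comes back to the route at target 35. Epoxidise 31 without a chiral catalyst (H2O2, NaOH, MeOH/THF, 0 °C → rt), which gives 32 mixed with the epimeric (αS,βR)-epoxide F1. Carry the mixture through the conditions of step 17 to obtain 35 together with the (2S,3S)-flavanonol diastereomer F2, and separate the two by preparative HPLC. They are diastereomers, not enantiomers, because the side-chain centre is already fixed as (R). The same separation also upgrades material from a partly selective step 16.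

Step 17 comes next. The 2,4-dioxygenated benzylic epoxide ionises very easily, so methanolysis, acyl or aryl shifts and some 2,3-cis product can compete with ring closure. The isopropenyl group next to the free 7-OH and the tertiary alcohol also limit how much acid can be used. The fallback sets out from epoxide 32 and comes back at target 35. Open the oxirane first with benzyl mercaptan (BnSH, catalytic SnCl4, CH2Cl2, −20 °C) at the benzylic carbon to give the β-benzylsulfanyl α-hydroxy ketone F3 (C-α unchanged in space, C-β epimers). Then remove the four MOM groups with HCl/MeOH at 0 °C, where no epoxide is left to rearrange, to give the pentahydroxy sulfide F4. Finally activate sulfur with AgBF4 (CH2Cl2, 0 °C) so that the 2′-OH closes ring C to the favoured 2,3-trans flavanonol 35.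

Step 13 is the third. The hindered aryllithium may deprotonate N-methoxy-N-methylacetamide instead of adding to it, returning 23. The fallback sets out from arene 23 and comes back at acetophenone 27. Generate 25 as in step 13, trap it with acetaldehyde at −78 °C to give the benzylic carbinol F5, and oxidise this with Dess–Martin periodinane (NaHCO3, CH2Cl2, rt) to 27; the tertiary alcohol and the alkene are not affected.

**Further compounds**
F1 | step 16 | {(2S,3R)-3-[2,4-bis(methoxymethoxy)phenyl]oxiran-2-yl}{3-[(2R)-5-hydroxy-5-methyl-2-(prop-1-en-2-yl)hexyl]-6-methoxy-2,4-bis(methoxymethoxy)phenyl}methanone | CC(C)(O)CC[C@H](Cc1c(OCOC)cc(OC)c(C(=O)[C@H]2O[C@@H]2c3ccc(OCOC)cc3OCOC)c1OCOC)C(C)=C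
F2 | step 16 | (2S,3S)-2-(2,4-dihydroxyphenyl)-3,7-dihydroxy-8-[(2R)-5-hydroxy-5-methyl-2-(prop-1-en-2-yl)hexyl]-5-methoxy-2,3-dihydro-4H-chromen-4-one | CC(C)(O)CC[C@H](Cc1c(O)cc(OC)c2c1O[C@@H](c1ccc(O)cc1O)[C@H](O)C2=O)C(C)=C
F3 | step 17 | (2S)-3-(benzylsulfanyl)-3-[2,4-bis(methoxymethoxy)phenyl]-2-hydroxy-1-{3-[(2R)-5-hydroxy-5-methyl-2-(prop-1-en-2-yl)hexyl]-6-methoxy-2,4-bis(methoxymethoxy)phenyl}propan-1-one (C3 epimers) | CC(C)(O)CC[C@H](Cc1c(OCOC)cc(OC)c(C(=O)[C@H](O)C(SCc2ccccc2)c2ccc(OCOC)cc2OCOC)c1OCOC)C(C)=C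
F4 | step 17 | (2S)-3-(benzylsulfanyl)-1-{2,4-dihydroxy-3-[(2R)-5-hydroxy-5-methyl-2-(prop-1-en-2-yl)hexyl]-6-methoxyphenyl}-3-(2,4-dihydroxyphenyl)-2-hydroxypropan-1-one (C3 epimers) | CC(C)(O)CC[C@H](Cc1c(O)cc(OC)c(C(=O)[C@H](O)C(SCc2ccccc2)c2ccc(O)cc2O)c1O)C(C)=C
F5 | step 13 | 1-{3-[(2R)-5-hydroxy-5-methyl-2-(prop-1-en-2-yl)hexyl]-6-methoxy-2,4-bis(methoxymethoxy)phenyl}ethan-1-ol (carbinol epimers) | CC(C)(O)CC[C@H](Cc1c(OCOC)cc(OC)c(C(C)O)c1OCOC)C(C)=C
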